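The dihydropyran ring of the chroman is disconnected across C4–C3 and O1–C2 into an ortho-quinone methide and isobutylene. The key step heats 3-bromo-2-(hydroxymethyl)phenol with isobutylene: dehydration unveils the quinone methide, which takes up the alkene in a regioselective [4+2] cycloaddition that forms both bonds, sets the gem-dimethyl carbon and rearomatises the ring. It exploits the ortho relationship of O1 on C8a and the benzylic C4 on C4a of the chroman benzene ring, with C2 as a cation-stabilising tertiary carbon. Sterically governed C–H borylation/oxidation then installs the 7-OH, and an alkyne/o-iodophenol annulation with a Claisen-derived reverse-prenylated iodophenol builds the benzofuran.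

Key step: step 2

Remark: the target has no stereocentre, so no stereocontrol is needed. Usual ring numbering is used (chroman: O1, C2, C3, C4, C4a, C5 to C8, C8a; benzofuran: O1, C2, C3, C3a, C4 to C7, C7a). Isobutylene is handled condensed in a pressure vessel.

Step 1
Reactants: 1 2-bromo-6-hydroxybenzaldehyde
Product: 2 3-bromo-2-(hydroxymethyl)phenol
Conditions: NaBH4, MeOH, 0 °C; aq. NH4Cl
Reagents that add atoms: none
Why: Borohydride reduction of the aldehyde to the primary benzylic alcohol should leave the aryl bromide and phenol untouched and gives the salicyl alcohol needed for quinone methide generation.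

Step 2
Reactants: 2 3-bromo-2-(hydroxymethyl)phenol; 3 isobutylene (2-methylpropene)
Product: 5 5-bromo-2,2-dimethylchroman, via o-quinone methide 4 (not isolated)
Conditions: isobutylene (condensed, about 40 equiv), toluene (0.05 M in 2), steel autoclave, 170 °C, 16 h
Reagents that add atoms: none
Why: Thermal 1,4-dehydration of the o-hydroxybenzyl alcohol 2 should give o-quinone methide 4, an electron-poor 1-oxadiene, which is intercepted by the electron-rich 1,1-disubstituted alkene 3 in an inverse-electron-demand hetero-Diels–Alder reaction that makes C4–C3 and O1–C2 together and is driven by rearomatisation. The closest known reaction type is the thermal o-quinone methide [4+2] chroman synthesis from salicyl alcohols and alkenes. The dihydropyran ring closes by a concerted, asynchronous [4+2] cycloaddition (4π C=C–C=O unit of 4 plus 2π of 3), with C–C bonding running ahead of C–O bonding. No stereocentre is formed, because C2 carries two methyl groups and C3 and C4 are methylene carbons. The step needs regioselectivity (2,2- rather than 3,3-dimethyl) and cross-reaction over self-reaction of 4: the first is secured by the polarisation of 4 (electrophilic exocyclic CH2, nucleophilic oxygen) matched to the nucleophilic CH2 terminus and cation-stabilising C(CH3)2 terminus of 3, the second by the large excess of 3, high dilution and the only weakly nucleophilic bromophenol ring of 2.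

Step 3
Reactants: 5 5-bromo-2,2-dimethylchroman
Product: 7 5-bromo-2,2-dimethylchroman-7-ol, via aryl pinacolboronate 6 (not isolated)
Conditions: [Ir(OMe)(1,5-cyclooctadiene)]2 (1.5 mol %), 4,4'-di-tert-butyl-2,2'-bipyridine (3 mol %), B2pin2 (1.0 equiv), THF, 80 °C; then Oxone (2KHSO5·KHSO4·K2SO4), acetone/H2O, 0 °C to rt
Reagents that add atoms: bis(pinacolato)diboron CC1(C)OB(OC1(C)C)B1OC(C)(C)C(C)(C)O1 (boryl group of intermediate 6); potassium peroxymonosulfate [K+].[O-]S(=O)(=O)OO (oxygen of the new hydroxyl)
Why: Iridium-catalysed aromatic C–H borylation is sterically controlled, so of the three aromatic C–H bonds only C7–H, which has no ortho substituent (C6–H lies next to bromine, C8–H next to O1), should react while the aryl bromide is tolerated, and Oxone oxidation of the C–B bond then gives the phenol at the same carbon (one-pot borylation/oxidation).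

Step 4
Reactants: 7 5-bromo-2,2-dimethylchroman-7-ol; 8 trimethylsilylacetylene
Product: 10 5-ethynyl-2,2-dimethylchroman-7-ol, via silylalkyne 9 (not isolated)
Conditions: Pd(PhCN)2Cl2 (3 mol %), [HP(t-Bu)3]BF4 (6 mol %), CuI (2 mol %), i-Pr2NH, 1,4-dioxane, 45 °C; then K2CO3, MeOH, rt, same flask
Reagents that add atoms: none
Why: Sonogashira coupling with the electron-rich bulky phosphine P(t-Bu)3 should engage the electron-rich, ortho-alkylated aryl bromide in the presence of the free phenol, and methanolysis of the alkynyl C–Si bond then liberates the terminal alkyne.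

Step 5
Reactants: 11 phloroglucinol (benzene-1,3,5-triol)
Product: 12 3,5-bis[(tert-butyldimethylsilyl)oxy]phenol
Conditions: TBSCl (2.0 equiv), imidazole (4.0 equiv), DMF, 0 °C to rt; chromatographic separation from mono- and tris-silyl ethers
Reagents that add atoms: tert-butyldimethylsilyl chloride CC(C)(C)[Si](C)(C)Cl
Why: Silylation of the three equivalent hydroxyls with two equivalents of silyl chloride should give the bis-silyl ether as the main component of a statistical mixture, leaving one phenol free for the later steps.

Step 6
Reactants: 12 3,5-bis[(tert-butyldimethylsilyl)oxy]phenol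
Product: 13 2-iodo-3,5-bis[(tert-butyldimethylsilyl)oxy]phenol
Conditions: NIS (1.0 equiv), CH2Cl2, −78 to −20 °C, dark
Reagents that add atoms: N-iodosuccinimide O=C1CCC(=O)N1I
Why: Electrophilic aromatic iodination of the strongly activated ring should occur ortho to the free hydroxyl, because C4 is shielded by two bulky silyloxy groups, and one equivalent of reagent at low temperature limits double iodination.

Step 7
Reactants: 13 2-iodo-3,5-bis[(tert-butyldimethylsilyl)oxy]phenol; 14 prenyl bromide (1-bromo-3-methylbut-2-ene)
Product: 15 1,5-bis[(tert-butyldimethylsilyl)oxy]-2-iodo-3-[(3-methylbut-2-en-1-yl)oxy]benzene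
Conditions: K2CO3, acetone, rt
Reagents that add atoms: none
Why: Williamson ether synthesis of the phenoxide at the primary allylic bromide (SN2) should give the O-prenyl ether, and anhydrous carbonate in acetone leaves the aryl silyl ethers intact.

Step 8
Reactants: 15 1,5-bis[(tert-butyldimethylsilyl)oxy]-2-iodo-3-[(3-methylbut-2-en-1-yl)oxy]benzene
Product: 17 2-iodo-6-(2-methylbut-3-en-2-yl)-3,5-bis[(tert-butyldimethylsilyl)oxy]phenol, via cyclohexadienone 16 (not isolated)
Conditions: PhNEt2, 185 °C, sealed tube, argon
Reagents that add atoms: none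
Why: The aromatic Claisen rearrangement ([3,3]-sigmatropic shift) should deliver the allyl unit with inversion, as the 1,1-dimethylallyl group, to the only unsubstituted ortho carbon, after which dienone 16 tautomerises to the phenol, and the basic solvent suppresses acid-catalysed addition of the new phenol to the vinyl group.

Step 9
Reactants: 17 2-iodo-6-(2-methylbut-3-en-2-yl)-3,5-bis[(tert-butyldimethylsilyl)oxy]phenol; 10 5-ethynyl-2,2-dimethylchroman-7-ol
Product: 19 5-[4,6-bis[(tert-butyldimethylsilyl)oxy]-7-(2-methylbut-3-en-2-yl)benzofuran-2-yl]-2,2-dimethylchroman-7-ol, via alkynylphenol 18 (not isolated)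
Conditions: Pd(PPh3)2Cl2 (5 mol %), CuI (10 mol %), Et3N, DMF, 60 °C, argon
Reagents that add atoms: none
Why: Sonogashira coupling of the aryl iodide followed by copper/amine-promoted 5-endo-dig addition of the ortho hydroxyl to the alkyne (o-iodophenol/alkyne benzofuran annulation) should give the 2-arylbenzofuran, and because the only free hydroxyl ortho to the alkyne is the one next to the 1,1-dimethylallyl group, that group must end at C7.

Step 10
Reactants: 19 5-[4,6-bis[(tert-butyldimethylsilyl)oxy]-7-(2-methylbut-3-en-2-yl)benzofuran-2-yl]-2,2-dimethylchroman-7-ol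
Product: 20 2-(7-hydroxy-2,2-dimethylchroman-5-yl)-7-(2-methylbut-3-en-2-yl)benzofuran-4,6-diol
Conditions: Bu4NF (2.5 equiv), AcOH (2.5 equiv), THF, 0 °C
Reagents that add atoms: none
Why: Fluoride-mediated cleavage of the two aryl silyl ethers under acetic acid buffering should free the phenols without acid or strong base, so the 1,1-dimethylallyl group, the chroman ether and the benzofuran remain intact.

Compound list
1 | 2-bromo-6-hydroxybenzaldehyde | O=Cc1c(O)cccc1Br | starting material
2 | 3-bromo-2-(hydroxymethyl)phenol | OCc1c(O)cccc1Br | intermediate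
3 | isobutylene (2-methylpropene) | C=C(C)C | starting material
4 | 5-bromo-6-methylidenecyclohexa-2,4-dien-1-one (o-quinone methide) | C=C1C(Br)=CC=CC1=O | intermediate
5 | 5-bromo-2,2-dimethylchroman | CC1(C)CCc2c(Br)cccc2O1 | intermediate
6 | 2-(5-bromo-2,2-dimethylchroman-7-yl)-4,4,5,5-tetramethyl-1,3,2-dioxaborolane | CC1(C)CCc2c(Br)cc(B3OC(C)(C)C(C)(C)O3)cc2O1 | intermediate
7 | 5-bromo-2,2-dimethylchroman-7-ol | CC1(C)CCc2c(Br)cc(O)cc2O1 | intermediate
8 | trimethylsilylacetylene | C#C[Si](C)(C)C | starting material
9 | 2,2-dimethyl-5-[(trimethylsilyl)ethynyl]chroman-7-ol | CC1(C)CCc2c(C#C[Si](C)(C)C)cc(O)cc2O1 | intermediate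
10 | 5-ethynyl-2,2-dimethylchroman-7-ol | C#Cc1cc(O)cc2c1CCC(C)(C)O2 | intermediate
11 | phloroglucinol (benzene-1,3,5-triol) | Oc1cc(O)cc(O)c1 | starting material
12 | 3,5-bis[(tert-butyldimethylsilyl)oxy]phenol | CC(C)(C)[Si](C)(C)Oc1cc(O)cc(O[Si](C)(C)C(C)(C)C)c1 | intermediate
13 | 2-iodo-3,5-bis[(tert-butyldimethylsilyl)oxy]phenol | Oc1cc(O[Si](C)(C)C(C)(C)C)cc(O[Si](C)(C)C(C)(C)C)c1I | intermediate
14 | prenyl bromide (1-bromo-3-methylbut-2-ene) | CC(C)=CCBr | starting material
15 | 1,5-bis[(tert-butyldimethylsilyl)oxy]-2-iodo-3-[(3-methylbut-2-en-1-yl)oxy]benzene | CC(C)=CCOc1cc(O[Si](C)(C)C(C)(C)C)cc(O[Si](C)(C)C(C)(C)C)c1I | intermediate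
16 | racemic 2-iodo-6-(2-methylbut-3-en-2-yl)-3,5-bis[(tert-butyldimethylsilyl)oxy]cyclohexa-2,4-dien-1-one | C=CC(C)(C)C1C(=O)C(I)=C(O[Si](C)(C)C(C)(C)C)C=C1O[Si](C)(C)C(C)(C)C | intermediate
17 | 2-iodo-6-(2-methylbut-3-en-2-yl)-3,5-bis[(tert-butyldimethylsilyl)oxy]phenol | C=CC(C)(C)c1c(O)c(I)c(O[Si](C)(C)C(C)(C)C)cc1O[Si](C)(C)C(C)(C)C | intermediate
18 | 2-[(7-hydroxy-2,2-dimethylchroman-5-yl)ethynyl]-6-(2-methylbut-3-en-2-yl)-3,5-bis[(tert-butyldimethylsilyl)oxy]phenol | C=CC(C)(C)c1c(O)c(C#Cc2cc(O)cc3c2CCC(C)(C)O3)c(O[Si](C)(C)C(C)(C)C)cc1O[Si](C)(C)C(C)(C)C | intermediate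
19 | 5-[4,6-bis[(tert-butyldimethylsilyl)oxy]-7-(2-methylbut-3-en-2-yl)benzofuran-2-yl]-2,2-dimethylchroman-7-ol | C=CC(C)(C)c1c(O[Si](C)(C)C(C)(C)C)cc(O[Si](C)(C)C(C)(C)C)c2cc(-c3cc(O)cc4c3CCC(C)(C)O4)oc12 | intermediate
20 | 2-(7-hydroxy-2,2-dimethylchroman-5-yl)-7-(2-methylbut-3-en-2-yl)benzofuran-4,6-diol | C=CC(C)(C)c1c(O)cc(O)c2cc(-c3cc(O)cc4c3CCC(C)(C)O4)oc12 | target

Total step count: 10
Longest linear sequence: 6 steps (steps 1, 2, 3, 4, 9, 10; the branch of steps 5, 6, 7, 8, 9, 10 is equally long)

Steps most likely to fail

Step 2 (key step). The quinone methide may be consumed by self-condensation (dimerisation, benzylation of unreacted phenol) faster than the weakly nucleophilic, volatile alkene captures it. The fallback sets out from 1 and comes back at 5. Addition of 2-methylallylmagnesium chloride (2.5 equiv, THF, 0 °C) to the aldehyde should give racemic 3-bromo-2-(1-hydroxy-3-methylbut-3-en-1-yl)phenol F1. Treatment with Et3SiH and CF3CO2H in CH2Cl2 (0 °C to rt) should then remove the benzylic hydroxyl by ionic hydrogenation and close the ether by Markovnikov addition of the phenol to the protonated 1,1-disubstituted alkene, giving 5. The two ring bonds are then made in separate polar events and not by cycloaddition.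

Step 8. At 185 °C the allyl unit may migrate to the iodinated ortho carbon and onward to C4, or iodine may be lost from the ring. The fallback sets out from 12 and comes back at 17, and keeps the halogen out of the thermal step. O-Prenylation of 12 with 14 (K2CO3, acetone) should give 1,3-bis[(tert-butyldimethylsilyl)oxy]-5-[(3-methylbut-2-en-1-yl)oxy]benzene F2. Its Claisen rearrangement (PhNEt2, 185 °C), with two equivalent ortho positions and no halogen, should give 2-(2-methylbut-3-en-2-yl)-3,5-bis[(tert-butyldimethylsilyl)oxy]phenol F3. Iodination with NIS (CH2Cl2, −78 °C) at the one remaining ortho position then gives 17. The activated arene should react far faster than the hindered monosubstituted alkene, and C4 stays shielded by two silyloxy groups.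

Step 6. Ortho/para selectivity may be poor, and double iodination may occur. The fallback sets out from 11 and comes back at 13, and moves the iodination to the symmetric triol, where only one mono-iodide is possible. Iodine with NaHCO3 in THF/H2O at 0 °C should give 2-iodobenzene-1,3,5-triol F4. Silylation with TBSCl (2.0 equiv) and imidazole in DMF at −20 °C should first take the unhindered hydroxyl para to iodine and then one of the two equivalent hydroxyls next to iodine, giving 13.

Further compounds
F1 | step 2 | racemic 3-bromo-2-(1-hydroxy-3-methylbut-3-en-1-yl)phenol | C=C(C)CC(O)c1c(O)cccc1Br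
F2 | step 8 | 1,3-bis[(tert-butyldimethylsilyl)oxy]-5-[(3-methylbut-2-en-1-yl)oxy]benzene | CC(C)=CCOc1cc(O[Si](C)(C)C(C)(C)C)cc(O[Si](C)(C)C(C)(C)C)c1
F3 | step 8 | 2-(2-methylbut-3-en-2-yl)-3,5-bis[(tert-butyldimethylsilyl)oxy]phenol | C=CC(C)(C)c1c(O)cc(O[Si](C)(C)C(C)(C)C)cc1O[Si](C)(C)C(C)(C)C
F4 | step 6 | 2-iodobenzene-1,3,5-triol | Oc1cc(O)c(I)c(O)c1
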